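**Plan** (locants: perhydro-6,8a-methanophenanthrene numbering; ring A = C-1 to C-4, C-4a, C-10a; ring B = C-4a, C-4b, C-8a, C-9, C-10, C-10a; norbornane = C-4b, C-5, C-6, C-7, C-8, C-8a with bridge C-11)
Retrosynthesis cuts C-1–Br (inversion of an axial alcohol), C-4–CH3 (Grignard) and the isopropyl group (from an ester), then the ring-B bond C-4a–C-4b.
C-4a and C-4b each lie α to an oxygen-bearing carbon (C-4 and C-5), a 1,4-dioxygenated pair of like polarity that a radical can unite; further cuts are C-10a–CH3 (cuprate), C-10–C-10a (B-alkyl Suzuki) and the norbornene (Diels–Alder).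
Forward: ring A arrives as an enantiopure 3-iodo-4-silyloxycyclohexenone, the norbornene as a Diels–Alder adduct that already is a silyl enol ether; the two are joined through the C-9/C-10 tether.
Ring B is closed last by cyclization of the C-4a α-keto radical onto the C-4b=C-5 silyl enol ether, which leaves C-4 a ketone and C-5 a protected alcohol.
Stereochemistry: CBS reduction sets the C-1 oxygen, which steers the methyl cuprate at C-10a and is finally inverted to bromide; the catalysed endo Diels–Alder sets C-6, C-8 and C-8a; the key step sets C-4a, C-4b and C-5; equatorial Grignard attack sets C-4.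

Key step: step 11

Remark: the antipode of the oxazaborolidinium catalyst in step 7 is assigned from the usual transition-state model for acrylate esters; if the sense proves opposite, the mirror-image catalyst is used.
Remark: compounds 1, 6 and 10 are taken as commercially available; 9 and 14 are used without purification.

**Step 1**
Reactants: 1 1,4-dioxaspiro[4.5]dec-6-en-8-one
Product: 2 7-iodo-1,4-dioxaspiro[4.5]dec-6-en-8-one
Conditions: I2, K2CO3, DMAP (cat.), THF/H2O, 23 °C
Reagents that add atoms: iodine, II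
Why: α-Iodination of the enone by amine addition, iodination and elimination (Baylis–Hillman-type mechanism) puts iodine on the α-carbon only, and the ketal is stable to the basic medium.

**Step 2**
Reactants: 2 7-iodo-1,4-dioxaspiro[4.5]dec-6-en-8-one
Product: 3 (8R)-7-iodo-1,4-dioxaspiro[4.5]dec-6-en-8-ol
Conditions: (S)-1-methyl-3,3-diphenyltetrahydro-1H,3H-pyrrolo[1,2-c][1,3,2]oxazaborole (20 mol %), BH3·SMe2, THF, −20 °C
Reagents that add atoms: none
Why: Corey–Bakshi–Shibata reduction, with the iodoalkenyl side as the large group, should deliver hydride to one face and set the carbinol centre (the future C-1 oxygen) under catalyst control.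

**Step 3**
Reactants: 3 (8R)-7-iodo-1,4-dioxaspiro[4.5]dec-6-en-8-ol
Product: 4 (4R)-4-hydroxy-3-iodocyclohex-2-en-1-one
Conditions: 1 M HCl, THF, 23 °C
Reagents that add atoms: water, O
Why: Acid-catalysed ketal hydrolysis unmasks the enone without touching the stereocentre, the carbonyl group disfavouring ionization of the allylic alcohol.

**Step 4**
Reactants: 4 (4R)-4-hydroxy-3-iodocyclohex-2-en-1-one
Product: 5 (4R)-3-iodo-4-(triethylsilyloxy)cyclohex-2-en-1-one
Conditions: Et3SiCl, imidazole, CH2Cl2, 0 °C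
Reagents that add atoms: chlorotriethylsilane, CC[Si](Cl)(CC)CC
Why: Standard silylation of the secondary alcohol; the triethylsilyl ether later directs the cuprate and can be removed beside a triisopropylsilyl ether.

**Step 5**
Reactants: 6 3-ethoxycyclopent-2-en-1-one
Product: 8 3-ethenylcyclopent-2-en-1-one, via allylic magnesium alkoxide 7 (not isolated)
Conditions: CH2=CHMgBr, THF, 0 °C; then 1 M HCl, 0 °C
Reagents that add atoms: vinylmagnesium bromide, C=C[Mg]Br; water, O
Why: Stork–Danheiser sequence: 1,2-addition to the vinylogous ester, then acid hydrolysis with allylic transposition, gives the 3-substituted enone.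

**Step 6**
Reactants: 8 3-ethenylcyclopent-2-en-1-one
Product: 9 1-ethenyl-3-(triisopropylsilyloxy)cyclopenta-1,3-diene
Conditions: LiN(i-Pr)2, THF, −78 °C; i-Pr3SiOTf, −78 °C; non-aqueous work-up, used at once
Reagents that add atoms: triisopropylsilyl trifluoromethanesulfonate, CC(C)[Si](OS(=O)(=O)C(F)(F)F)(C(C)C)C(C)C
Why: Kinetic α′-deprotonation of the cyclopentenone and O-silylation give the cross-conjugated 2-silyloxy diene, which is used at once to forestall 1,5-hydrogen shifts.

**Step 7**
Reactants: 9 1-ethenyl-3-(triisopropylsilyloxy)cyclopenta-1,3-diene; 10 2,2,2-trifluoroethyl prop-2-enoate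
Product: 11 2,2,2-trifluoroethyl (1S,2R,4S)-1-ethenyl-5-(triisopropylsilyloxy)bicyclo[2.2.1]hept-5-ene-2-carboxylate (ester endo)
Conditions: oxazaborolidinium salt from (S)-1-(2-methylphenyl)-3,3-diphenyltetrahydro-1H,3H-pyrrolo[1,2-c][1,3,2]oxazaborole and HN(SO2CF3)2 (10 mol %), CH2Cl2, −78 °C
Reagents that add atoms: none
Why: Catalytic enantioselective Diels–Alder reaction of a 2-silyloxy diene with an acrylate: the silyloxy ("para") and 1-vinyl ("ortho") groups send the ester carbon to the substituted diene terminus, the endo transition state puts the ester anti to the one-carbon bridge, and the chiral Lewis acid shields one acrylate face, so C-6, C-8 and C-8a are set together.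

**Step 8**
Reactants: 11 the Diels–Alder adduct; 5 (4R)-3-iodo-4-(triethylsilyloxy)cyclohex-2-en-1-one
Product: 13 2,2,2-trifluoroethyl 1-{2-[(6R)-3-oxo-6-(triethylsilyloxy)cyclohex-1-en-1-yl]ethyl}-5-(triisopropylsilyloxy)bicyclo[2.2.1]hept-5-ene-2-endo-carboxylate (bicycle as in 11), via alkylborane 12 (not isolated)
Conditions: 9-BBN-H, THF, 23 °C; then 5, PdCl2(dppf) (5 mol %), AsPh3, Cs2CO3, DMF/H2O, 23 °C
Reagents that add atoms: none
Why: 9-BBN hydroborates the monosubstituted alkene anti-Markovnikov much faster than the hindered trisubstituted silyl enol ether, and B-alkyl Suzuki–Miyaura coupling with the β-iodoenone joins C-10 to C-10a without acid, so the silyl groups and the ester survive.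

**Step 9**
Reactants: 13 the enone
Product: 14 2,2,2-trifluoroethyl 1-{2-[1-methyl-6-(triethylsilyloxy)-3-(trimethylsilyloxy)cyclohex-2-en-1-yl]ethyl}-5-(triisopropylsilyloxy)bicyclo[2.2.1]hept-5-ene-2-endo-carboxylate (methyl trans to the triethylsilyloxy group)
Conditions: Me2CuLi, Me3SiCl, Et2O/THF, −78 to −40 °C; Et3N, then aq. NaHCO3; used crude
Reagents that add atoms: lithium dimethylcuprate, [Li+].C[Cu-]C; chlorotrimethylsilane, C[Si](C)(C)Cl
Why: Chlorosilane-accelerated cuprate conjugate addition to the β,β-disubstituted enone occurs anti to the adjacent silyloxy group (held pseudoaxial by allylic strain with the C-10 chain), setting quaternary C-10a, and the enolate is trapped regiospecifically toward C-4a.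

**Step 10**
Reactants: 14 the bis(silyl enol ether)
Product: 16 3-methyl-3-{2-[2-endo-(2-hydroxypropan-2-yl)-5-(triisopropylsilyloxy)bicyclo[2.2.1]hept-5-en-1-yl]ethyl}-2-(phenylselanyl)-4-(triethylsilyloxy)cyclohexan-1-one (either configuration at C-2), via dilithium enolate alkoxide 15 (not isolated)
Conditions: MeLi (4.5 equiv), THF, −78 to 0 °C; then PhSeBr, −78 °C; aq. NH4Cl
Reagents that add atoms: methyllithium, C[Li]; benzeneselenenyl bromide, Br[Se]c1ccccc1
Why: MeLi cleaves the trimethylsilyl enol ether to the regiodefined lithium enolate (the bulkier silyl groups are inert) and converts the ester to the dimethylcarbinol by double addition; enolate selenenylation at C-4a then gives the radical precursor, whose configuration at that carbon is of no consequence.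

**Step 11**
Reactants: 16 the α-phenylselanyl ketone
Product: 17 8-(2-hydroxypropan-2-yl)-10a-methyl-1-(triethylsilyloxy)-5-(triisopropylsilyloxy)perhydro-6,8a-methanophenanthren-4-one (centres as in 23; C-1 oxygen axial)
Conditions: Bu3SnH (1.3 equiv, syringe pump), AIBN (0.2 equiv), PhH (0.005 M), 80 °C; then DBU, PhMe, 60 °C
Reagents that add atoms: none
Why: Bu3Sn• abstracts the PhSe group to give the electrophilic α-keto radical at C-4a, which adds to C-4b, the nucleophilic β-carbon of the strained C-4b=C-5 silyl enol ether, and the α-silyloxy radical left at C-5 takes a hydrogen atom from Bu3SnH, so that C-4 stays a ketone while C-5 emerges as a silyl-protected secondary alcohol. The closest known reaction type is the tin hydride-mediated cyclization of α-carbonyl radicals, generated from α-seleno or α-halo ketones, onto electron-rich alkenes such as enol ethers. Ring B is closed in the 6-exo-trig mode through a chair-like transition state. C-4b is set by attack on the exo face of the norbornene, the face that the two-carbon tether from the C-8a bridgehead reaches without strain and the one bicyclo[2.2.1]heptenes prefer anyway, and C-4a is set by the chair, in which C-4 must lie equatorial because the axial site is syn-axial to the C-11 bridge methylene on C-8a; since C-4a is α to the ketone, the DBU treatment drives any epimer to this same trans-fused isomer. C-5 is set by hydrogen transfer to the exo lobe of the pyramidal α-silyloxy radical, the endo face being screened by the endo hydrogen at C-7, which leaves the silyloxy group endo and trans to the new exo bond. The step needs ring closure to outrun direct reduction of the first radical, which the polarity match, the strain of the alkene, high dilution and slow addition of the stannane secure, and it needs attack at C-4b and not at C-5, which the polarization of the enol ether and the six- over seven-membered ring size secure.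

**Step 12**
Reactants: 17 the tetracyclic hydroxy ketone
Product: 18 10a-methyl-8-(prop-1-en-2-yl)-1-(triethylsilyloxy)-5-(triisopropylsilyloxy)perhydro-6,8a-methanophenanthren-4-one
Conditions: SOCl2, pyridine, CH2Cl2, −20 °C
Reagents that add atoms: none
Why: Dehydration of the tertiary carbinol through its chlorosulfite (E2, pyridine takes a methyl hydrogen) gives the isopropenyl group; the ketone and silyl ethers are inert at low temperature, and any isopropylidene isomer converges in the next step.

**Step 13**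
Reactants: 18 the isopropenyl ketone
Product: 19 10a-methyl-8-(propan-2-yl)-1-(triethylsilyloxy)-5-(triisopropylsilyloxy)perhydro-6,8a-methanophenanthren-4-one
Conditions: H2 (1 atm), palladium on carbon (Pd/C), EtOAc, 23 °C
Reagents that add atoms: none
Why: Heterogeneous hydrogenation of the 1,1-disubstituted alkene gives the isopropyl group without disturbing C-8 (set in step 7); the ketone and silyl ethers are inert.

**Step 14**
Reactants: 19 the isopropyl ketone
Product: 21 4,10a-dimethyl-8-(propan-2-yl)-5-(triisopropylsilyloxy)perhydro-6,8a-methanophenanthrene-1,4-diol (both hydroxyl groups axial), via tertiary magnesium alkoxide 20 (not isolated)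
Conditions: MeMgBr, THF, −78 to 0 °C; then 1 M HCl, THF/H2O, 23 °C
Reagents that add atoms: methylmagnesium bromide, C[Mg]Br
Why: Grignard addition to the C-4 ketone takes the equatorial trajectory because the axial one is blocked by the syn-axial C-10a methyl group, giving the axial tertiary alcohol, and the acidic work-up cleaves only the triethylsilyl ether.

**Step 15**
Reactants: 21 the diol
Product: 22 1-bromo-4,10a-dimethyl-8-(propan-2-yl)-5-(triisopropylsilyloxy)perhydro-6,8a-methanophenanthren-4-ol (bromine equatorial)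
Conditions: CBr4, P(n-C8H17)3, PhMe, 70 °C
Reagents that add atoms: tetrabromomethane, BrC(Br)(Br)Br
Why: Appel reaction: the axial secondary alcohol is activated as its alkoxyphosphonium salt and displaced by bromide with inversion (SN2) to the equatorial bromide, the tertiary alcohol being too hindered to be activated.

**Step 16**
Reactants: 22 the silyl-protected bromide
Product: 23 CNP0295684.1
Conditions: Bu4NF, THF, 23 to 50 °C
Reagents that add atoms: none
Why: Fluoride-induced silyl ether cleavage frees the C-5 alcohol; the equatorial bromide has no anti-periplanar hydrogen for E2 and the tertiary alcohol is inert.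

**Compound list**
1 | 1,4-dioxaspiro[4.5]dec-6-en-8-one | O=C1C=CC2(CC1)OCCO2 | starting material
2 | 7-iodo-1,4-dioxaspiro[4.5]dec-6-en-8-one | O=C1C(I)=CC2(CC1)OCCO2 | intermediate
3 | (8R)-7-iodo-1,4-dioxaspiro[4.5]dec-6-en-8-ol | O[C@H]1C(I)=CC2(CC1)OCCO2 | intermediate
4 | (4R)-4-hydroxy-3-iodocyclohex-2-en-1-one | O=C1C=C(I)[C@H](O)CC1 | intermediate
5 | (4R)-3-iodo-4-(triethylsilyloxy)cyclohex-2-en-1-one | O=C1C=C(I)[C@H](O[Si](CC)(CC)CC)CC1 | intermediate
6 | 3-ethoxycyclopent-2-en-1-one | CCOC1=CC(=O)CC1 | starting material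
7 | bromomagnesium 1-ethenyl-3-ethoxycyclopent-2-en-1-olate (racemic) | CCOC1=CC(O[Mg]Br)(C=C)CC1 | intermediate
8 | 3-ethenylcyclopent-2-en-1-one | O=C1C=C(C=C)CC1 | intermediate
9 | 1-ethenyl-3-(triisopropylsilyloxy)cyclopenta-1,3-diene | C=CC1=CC(O[Si](C(C)C)(C(C)C)C(C)C)=CC1 | intermediate
10 | 2,2,2-trifluoroethyl prop-2-enoate | C=CC(=O)OCC(F)(F)F | starting material
11 | 2,2,2-trifluoroethyl (1S,2R,4S)-1-ethenyl-5-(triisopropylsilyloxy)bicyclo[2.2.1]hept-5-ene-2-carboxylate (ester endo) | FC(F)(F)COC(=O)[C@@H]1C[C@H]2C[C@]1(C=C)C=C2O[Si](C(C)C)(C(C)C)C(C)C | intermediate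
12 | 2,2,2-trifluoroethyl 1-[2-(9-borabicyclo[3.3.1]nonan-9-yl)ethyl]-5-(triisopropylsilyloxy)bicyclo[2.2.1]hept-5-ene-2-endo-carboxylate (bicycle as in 11) | FC(F)(F)COC(=O)[C@@H]1C[C@H]2C[C@]1(CCB3C4CCCC3CCC4)C=C2O[Si](C(C)C)(C(C)C)C(C)C | intermediate
13 | 2,2,2-trifluoroethyl 1-{2-[(6R)-3-oxo-6-(triethylsilyloxy)cyclohex-1-en-1-yl]ethyl}-5-(triisopropylsilyloxy)bicyclo[2.2.1]hept-5-ene-2-endo-carboxylate | FC(F)(F)COC(=O)[C@@H]1C[C@H]2C[C@]1(CCC3=CC(=O)CC[C@H]3O[Si](CC)(CC)CC)C=C2O[Si](C(C)C)(C(C)C)C(C)C | intermediate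
14 | 2,2,2-trifluoroethyl 1-{2-[1-methyl-6-(triethylsilyloxy)-3-(trimethylsilyloxy)cyclohex-2-en-1-yl]ethyl}-5-(triisopropylsilyloxy)bicyclo[2.2.1]hept-5-ene-2-endo-carboxylate (methyl trans to OSiEt3) | FC(F)(F)COC(=O)[C@@H]1C[C@H]2C[C@]1(CC[C@@]3(C)C=C(O[Si](C)(C)C)CC[C@H]3O[Si](CC)(CC)CC)C=C2O[Si](C(C)C)(C(C)C)C(C)C | intermediate
15 | dilithium enolate alkoxide of 14 (lithium enolate toward C-4a, lithium 2-propanolate on the bicycle) | [Li]OC(C)(C)[C@@H]1C[C@H]2C[C@]1(CC[C@@]3(C)C=C(O[Li])CC[C@H]3O[Si](CC)(CC)CC)C=C2O[Si](C(C)C)(C(C)C)C(C)C | intermediate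
16 | 3-methyl-3-{2-[2-endo-(2-hydroxypropan-2-yl)-5-(triisopropylsilyloxy)bicyclo[2.2.1]hept-5-en-1-yl]ethyl}-2-(phenylselanyl)-4-(triethylsilyloxy)cyclohexan-1-one (3-methyl trans to 4-OSiEt3; C-2 either way) | CC(C)(O)[C@@H]1C[C@H]2C[C@]1(CC[C@@]3(C)C([Se]c4ccccc4)C(=O)CC[C@H]3O[Si](CC)(CC)CC)C=C2O[Si](C(C)C)(C(C)C)C(C)C | intermediate
17 | 8-(2-hydroxypropan-2-yl)-10a-methyl-1-(triethylsilyloxy)-5-(triisopropylsilyloxy)perhydro-6,8a-methanophenanthren-4-one (trans A/B, ring B exo on the norbornane, C-5 oxygen endo, C-1 oxygen axial) | CC(C)(O)[C@@H]1C[C@H]2C[C@@]13CC[C@]1(C)[C@H](O[Si](CC)(CC)CC)CCC(=O)[C@H]1[C@@H]3[C@H]2O[Si](C(C)C)(C(C)C)C(C)C | intermediate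
18 | 10a-methyl-8-(prop-1-en-2-yl)-1-(triethylsilyloxy)-5-(triisopropylsilyloxy)perhydro-6,8a-methanophenanthren-4-one | C=C(C)[C@@H]1C[C@H]2C[C@@]13CC[C@]1(C)[C@H](O[Si](CC)(CC)CC)CCC(=O)[C@H]1[C@@H]3[C@H]2O[Si](C(C)C)(C(C)C)C(C)C | intermediate
19 | 10a-methyl-8-(propan-2-yl)-1-(triethylsilyloxy)-5-(triisopropylsilyloxy)perhydro-6,8a-methanophenanthren-4-one | CC(C)[C@@H]1C[C@H]2C[C@@]13CC[C@]1(C)[C@H](O[Si](CC)(CC)CC)CCC(=O)[C@H]1[C@@H]3[C@H]2O[Si](C(C)C)(C(C)C)C(C)C | intermediate
20 | bromomagnesium alkoxide of 4,10a-dimethyl-8-(propan-2-yl)-1-(triethylsilyloxy)-5-(triisopropylsilyloxy)perhydro-6,8a-methanophenanthren-4-ol | CC(C)[C@@H]1C[C@H]2C[C@@]13CC[C@]1(C)[C@H](O[Si](CC)(CC)CC)CC[C@@](C)(O[Mg]Br)[C@H]1[C@@H]3[C@H]2O[Si](C(C)C)(C(C)C)C(C)C | intermediate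
21 | 4,10a-dimethyl-8-(propan-2-yl)-5-(triisopropylsilyloxy)perhydro-6,8a-methanophenanthrene-1,4-diol (C-1 and C-4 hydroxyl groups axial) | CC(C)[C@@H]1C[C@H]2C[C@@]13CC[C@]1(C)[C@H](O)CC[C@@](C)(O)[C@H]1[C@@H]3[C@H]2O[Si](C(C)C)(C(C)C)C(C)C | intermediate
22 | 1-bromo-4,10a-dimethyl-8-(propan-2-yl)-5-(triisopropylsilyloxy)perhydro-6,8a-methanophenanthren-4-ol (bromine equatorial) | CC(C)[C@@H]1C[C@H]2C[C@@]13CC[C@]1(C)[C@@H](Br)CC[C@@](C)(O)[C@H]1[C@@H]3[C@H]2O[Si](C(C)C)(C(C)C)C(C)C | intermediate
23 | CNP0295684.1, 1-bromo-4,10a-dimethyl-8-(propan-2-yl)perhydro-6,8a-methanophenanthrene-4,5-diol (Br equatorial, C-4 OH axial, trans A/B, ring B exo, C-5 OH endo, isopropyl endo) | CC(C)[C@@H]1C[C@H]2C[C@@]13CC[C@]1(C)[C@@H](Br)CC[C@@](C)(O)[C@H]1[C@@H]3[C@H]2O | target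

**Step count**
Total: 16 steps. Longest linear sequence: 13 steps (steps 1–4, then 8–16).

**Steps most likely to fail**

Step 11. The first radical may be reduced before it cyclizes, or hydrogen may be delivered to C-5 with poor facial selectivity. The fallback sets out from 14 and comes back at 17. Oxidative coupling of the two enol silanes of 14 with (NH4)2Ce(NO3)6 and NaHCO3 in MeCN at −30 °C, followed by DBU equilibration of the two α-centres, would give the trifluoroethyl ester 1,4-diketone F1. LiN(i-Pr)2/Me3SiCl at −78 °C would mask the C-4 ketone as the C-3 enol trimethylsilyl ether F2, since the C-5 ketone has only a tertiary endo α-hydrogen and is not enolized. LiAlH(Ot-Bu)3 in THF at −40 °C would reduce the C-5 ketone from the exo face to the endo alcohol F3, and i-Pr3SiOTf/2,6-lutidine would give the C-5 triisopropylsilyl ether F4. Excess MeLi would then convert the ester to the dimethylcarbinol and cleave the enol silane, the enolate returning the C-4 ketone on protonation, which is 17.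

Step 7. The silyloxy diene may isomerize by 1,5-hydrogen shift before cycloaddition, the reaction may stop at a Michael adduct without ring closure, or facial control by the catalyst may be insufficient. The fallback sets out from 9 and comes back at 11. Et2AlCl-promoted cycloaddition of 9 with (4S)-3-acryloyl-4-benzyl-1,3-oxazolidin-2-one in CH2Cl2 at −78 °C, in which the chelated dienophile is shielded on one face by the benzyl group, would give the N-acyloxazolidinone cycloadduct F5. LiOCH2CF3 in THF at 0 °C would exchange the auxiliary for the trifluoroethyl ester and give 11.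

Step 15. Elimination toward C-2 or migration of the C-10a methyl group may compete with backside attack of bromide at the neopentyl centre. The fallback sets out from 21 and comes back at 22. Swern oxidation of the C-1 alcohol would give the C-1 ketone F6 (the tertiary alcohol is inert), and N2H4·H2O/Et3N in EtOH at 80 °C its hydrazone F7. N-Bromosuccinimide in pyridine would give the C-1=C-2 vinyl bromide F8, the only direction open next to quaternary C-10a. Hydrogen-atom-transfer hydrogenation with Mn(dpm)3, PhSiH3 and t-BuOOH in i-PrOH would reduce the alkene without loss of bromine; hydrogen reaches C-1 on the face anti to the axial C-10a methyl group, so bromine ends equatorial, which is 22.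

**Further compounds**
F1 | step 11 | 2,2,2-trifluoroethyl 10a-methyl-4,5-dioxo-1-(triethylsilyloxy)perhydro-6,8a-methanophenanthrene-8-carboxylate (trans A/B, ring B exo) | FC(F)(F)COC(=O)[C@@H]1C[C@H]2C[C@@]13CC[C@]1(C)[C@H](O[Si](CC)(CC)CC)CCC(=O)[C@H]1[C@@H]3C2=O
F2 | step 11 | C-3 enol trimethylsilyl ether of F1 (4-trimethylsilyloxy, C-3=C-4 alkene, C-5 ketone free) | FC(F)(F)COC(=O)[C@@H]1C[C@H]2C[C@@]13CC[C@]1(C)[C@H](O[Si](CC)(CC)CC)CC=C(O[Si](C)(C)C)[C@H]1[C@@H]3C2=O
F3 | step 11 | C-5 endo alcohol of F2 | FC(F)(F)COC(=O)[C@@H]1C[C@H]2C[C@@]13CC[C@]1(C)[C@H](O[Si](CC)(CC)CC)CC=C(O[Si](C)(C)C)[C@H]1[C@@H]3[C@H]2O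
F4 | step 11 | C-5 triisopropylsilyl ether of F3 | FC(F)(F)COC(=O)[C@@H]1C[C@H]2C[C@@]13CC[C@]1(C)[C@H](O[Si](CC)(CC)CC)CC=C(O[Si](C)(C)C)[C@H]1[C@@H]3[C@H]2O[Si](C(C)C)(C(C)C)C(C)C
F5 | step 7 | (4S)-4-benzyl-3-{[(1S,2R,4S)-1-ethenyl-5-(triisopropylsilyloxy)bicyclo[2.2.1]hept-5-en-2-yl]carbonyl}-1,3-oxazolidin-2-one (acyl group endo) | O=C1OC[C@H](Cc2ccccc2)N1C(=O)[C@@H]3C[C@H]4C[C@]3(C=C)C=C4O[Si](C(C)C)(C(C)C)C(C)C
F6 | step 15 | 4-hydroxy-4,10a-dimethyl-8-(propan-2-yl)-5-(triisopropylsilyloxy)perhydro-6,8a-methanophenanthren-1-one | CC(C)[C@@H]1C[C@H]2C[C@@]13CC[C@]1(C)C(=O)CC[C@@](C)(O)[C@H]1[C@@H]3[C@H]2O[Si](C(C)C)(C(C)C)C(C)C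
F7 | step 15 | hydrazone of F6 at C-1 | CC(C)[C@@H]1C[C@H]2C[C@@]13CC[C@]1(C)C(=NN)CC[C@@](C)(O)[C@H]1[C@@H]3[C@H]2O[Si](C(C)C)(C(C)C)C(C)C
F8 | step 15 | C-1=C-2 vinyl bromide: 1-bromo-4,10a-dimethyl-8-(propan-2-yl)-5-(triisopropylsilyloxy)-1,2-didehydroperhydro-6,8a-methanophenanthren-4-ol | CC(C)[C@@H]1C[C@H]2C[C@@]13CC[C@]1(C)C(Br)=CC[C@@](C)(O)[C@H]1[C@@H]3[C@H]2O[Si](C(C)C)(C(C)C)C(C)C
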